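A small charge of pre-initiator, 0.25 mM, stands against 0.050 M of free monomer in this closed flask, and the oak run is this same flask, followed so far.

- oak: free monomer 0.050 M; pre-initiator 0.25 mM; the very flask that is asked about, followed so far
- flask: free monomer 0.050 M; pre-initiator 0.25 mM; time 1.5 h

oak run (percent of the free monomer charged)

| time / min | monomer in chains / % | free monomer / % |
|---|---|---|
| 5.00 | 6.1 | 93.4 |
| 10.0 | 22.7 | 77.4 |
| 15.0 | 38.9 | 61.0 |
| 20.0 | 50.3 | 49.4 |

(scatter of a reading: 0.3 percentage points)

* whether the average number of monomer units in a chain (chains begun, living or dead) reaches 70 by 1.5 h (no / yes)
* average number of monomer units in a chain (chains begun, living or dead) at 1.5 h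

- the average divides the monomer in chains by the number of chains begun, living and dead together
- the earlier runs do not show the number of chains; that part of a forecast is a guess

The quantity to carry is the charge ratio R, free monomer charged over pre-initiator charged 200, the target degree of polymerization at full conversion. The readings do not show the number of chains, so my own reckoning guesses one chain per pre-initiator molecule; the length L is then R times the fraction of the charged free monomer that stands as monomer in chains.

Fraction for L = 70: 35.0%; the reading at 15.0 min is 38.9%.

L at 20.0 min: R × 50.3% = 101.

L at 1.5 h, with a final fraction near 0.7: 140.

That fraction is my judgement from the readings, whose last gain is 11 percentage points after 16 points. On that guess the flask should stand past 70 by 1.5 h, and it stays closed, with nothing added, so that R holds.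

The forecast says yes and 165, above my 140, on the ground that “Incomplete initiation raises it”.

The flask gives yes and a length of 133 at 1.5 h.

    pre-initiator → initiator (k = 0.0900 min⁻¹)
    living end + monomer in chains → dead end (k = 0.0730 M⁻¹ min⁻¹)
    free monomer + initiator → living end + monomer in chains (k = 17.0 M⁻¹ min⁻¹)
    free monomer + living end → monomer in chains + living end, rate k4*[living end]*[free monomer] (k = 600 M⁻¹ min⁻¹)
    monomer in chains + living end → free monomer + living end, rate k5*[living end] as long as [monomer in chains] is above zero (k = 10.0 min⁻¹)

Free monomer in the flask stands at 33.9% of its charge at 0.750 h and at 33.3% at 1.50 h. R times the flask's 66.6% in chains at 1.50 h gives 133. With half the pre-initiator, R is 400 and the run ends at a length of 266, which is 66.4% of that R.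

(The data were computed for an exercise, noise included.)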